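All runs were computed with constants of no real substance, and the scatter is random.

Through the 8.0 h of summer and winter, which differ in their charge of racemization catalyst, I follow one rate.

| flask | left-handed substrate | right-handed substrate | solid reagent | racemization catalyst | remark | time |
|---|---|---|---|---|---|---|
| alpha | 0.075 M | 0.075 M | 0.20 M | 0.22 mM | run made earlier |  |
| summer | 0.050 M | 0.050 M | 0.200 M | 0.22 mM |  | 8.0 h |
| winter | 0.050 M | 0.050 M | 0.200 M | 0.080 mM |  | 8.0 h |
alpha run (percent of the left-handed substrate and right-handed substrate together charged)

| time / min | right-handed substrate / % | left-handed substrate / % |
|---|---|---|
| 5.00 | 50.3 | 49.5 |
| 15.0 | 49.2 | 49.7 |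
| 25.0 | 48.1 | 47.6 |
| 40.0 | 48.3 | 46.5 |
| 60.0 | 48.3 | 43.8 |
| 80.0 | 44.2 | 41.7 |
| 90.0 | 46.3 | 41.1 |

(scatter of a reading: 1 percentage point)
- partner is single-handed; left-handed substrate and right-handed substrate are mirror images of each other, charged as a racemate, each of them at the stated concentration
- solid, in amounts per volume of the solution: solid reagent
- at the start none of the solid reagent is in solution
- an excess is below zero if the other one leads
- no earlier run changes the charge of racemization catalyst; that part of a forecast is a guess
- the handed part of partner does not stay in what it makes, so the products of the two hands are mirror images too
* which of the two ends with the higher excess of right-handed substrate over left-handed substrate among what is left of the two ("neither" if they lie within 2 percentage points) (summer / winter / neither)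
* excess of right-handed substrate over left-handed substrate among what is left of the two at the end, summer
* excess of right-handed substrate over left-handed substrate among what is left of the two at the end, winter

At 90.0 min the alpha run reads 41.1 % left-handed substrate against 46.3 % right-handed. I assume each hand falls at its own steady pseudo-first-order rate, so the logarithm of right-handed over left-handed substrate climbs in a straight line. The alpha readings from 60.0 min on give a climb of 0.0718 /h, a reading with its scatter, and I call this the split rate. A first-order rate takes no account of the substrate charge, so I carry it over although summer has 0.667 of the alpha charge of each substrate. Integrated, the ratio of the hands after 8.0 h is the exponential of rate times time, 1.78, and the excess is that ratio less one over that ratio plus one, 27.9 %.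

One thing that can slow the climb is the racemization catalyst, which has nothing to even out while the hands are equal but pulls back harder as the excess grows. The alpha run, with summer's catalyst charge, felt that pull at small excess, so I put summer under 27.9 %. Winter has 0.364 of that charge, so I put it above 27.9 %, by an amount I can only guess.

The forecast says winter, with 14 % for summer and 25 % for winter, which puts winter below my 27.9 %, and it expects that summer “should be held down more”.

The flasks give 19.8 % for summer and 38.9 % for winter, so winter ends higher.

    partner + left-handed substrate → left-handed product (k = 37.0 /M/h)
    partner + right-handed substrate → right-handed product (k = 0.990 /M/h)
    left-handed substrate + racemization catalyst ⇌ right-handed substrate + racemization catalyst, rate k3*[racemization catalyst]*[left-handed substrate] forward; the back reaction follows from the equilibrium constant (k = 2900 /M/h)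
    solid reagent ⇌ partner, rate k4*(cs4 - [partner]) while solid is left; crystals form when [partner] > cs4 (solubility = 7.50 mM, k = 5.80 /h)
    racemization catalyst ⇌ dormant form (K = 14.0, k = 0.130 /h)
    2 partner → self-condensation product (k = 2.70 /M/h)

Turned back through the same formula, winter's excess means an average split rate of 0.103 /h over its 8.0 h, which is 1.43 times the alpha reading, and summer's means an average of 0.0501 /h, which is 0.698 times it. Now I read the winter flask at 15 h. The alpha rate gives 49.2 % there, and winter's own rate gives 64.8 %. That neighbouring flask stands at 61.7 %.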